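## Retrosynthetic overview

1. Norkurarinol ⇐ its tris-MOM ether. Rings A and B are bought as resorcinol; ring C is the only ring built and is closed last, by an enantioselective 6-endo oxa-Michael addition of a 2'-hydroxychalcone that sets C2.
2. Chalcone ⇐ Claisen–Schmidt union of a ring A acetophenone (side chain already in place) with 2,4-bis(methoxymethoxy)benzaldehyde (ring B, from resorcinol by Vilsmeier formylation).
3. Acetophenone ⇐ ortho-lithiation/acetylation of a 2-alkylphloroglucinol triether. SEM on O1/O7 and MOM on O5 make the later ring closure regiospecific.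
4. Side-chain stereocentre ⇐ two consecutive 1,2-metallate shifts on boron: Pd-catalysed conjunctive coupling of an alkyl boronate, vinyllithium and the aryl bromide (alkyl migrates from B to C, sets R), then Zweifel olefination (stereoretentive shift that brings in the isopropenyl group).
5. Aryl bromide ⇐ resorcinol (SEM ethers, ortho-lithiation/bromination, Ir-catalysed C–H borylation/oxidation for the third oxygen); alkyl boronate ⇐ 2-methylbut-3-en-2-ol (silylation, hydroboration).

Assumption: (Rp,Rp)-MandyPhos (step 7) is taken to be the antipode that gives the R boronate; if the sense of induction is the opposite, the mirror-image ligand is used. The TRIP enantiomer in step 14 is the one that gives the 2S flavanone.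

## Route

Step 1
Reactants: 1 resorcinol
Product: 2 1,3-bis{[2-(trimethylsilyl)ethoxy]methoxy}benzene
Conditions: SEMCl, i-Pr2NEt, CH2Cl2, 0 to 25 °C
Reagents that add atoms: 2-(trimethylsilyl)ethoxymethyl chloride (SEMCl), C[Si](C)(C)CCOCCl
Why: Two-fold Williamson-type O-alkylation of the phenol; SEM is chosen because it directs ortho-lithiation and is later cleaved by fluoride without touching MOM.

Step 2
Reactants: 2 1,3-bis{[2-(trimethylsilyl)ethoxy]methoxy}benzene
Product: 4 2-bromo-1,3-bis{[2-(trimethylsilyl)ethoxy]methoxy}benzene, via aryllithium 3 (not isolated)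
Conditions: n-BuLi, THF, 0 °C; then BrCl2CCCl2Br, −78 to 25 °C
Reagents that add atoms: n-butyllithium, [Li]CCCC (lithium of 3); 1,2-dibromo-1,1,2,2-tetrachloroethane, BrC(Cl)(Cl)C(Cl)(Cl)Br
Why: Directed ortho-metalation removes the C–H flanked by the two acetal oxygens, and the aryllithium is brominated by the positive-bromine donor.

Step 3
Reactants: 4 2-bromo-1,3-bis{[2-(trimethylsilyl)ethoxy]methoxy}benzene
Product: 6 4-bromo-3,5-bis{[2-(trimethylsilyl)ethoxy]methoxy}phenol, via arylboronic ester 5 (not isolated)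
Conditions: B2pin2, [Ir(OMe)(cod)]2 (1.5 mol%), dtbpy (3 mol%), THF, 80 °C; then H2O2, NaOH aq, THF, 0 °C
Reagents that add atoms: bis(pinacolato)diboron, CC1(C)OB(OC1(C)C)B1OC(C)(C)C(C)(C)O1 (boron of 5); hydrogen peroxide, OO (oxygen of 6)
Why: Sterically controlled iridium-catalysed C–H borylation hits the only C–H without an ortho substituent (para to Br), and peroxide oxidation of the C–B bond gives the phenol that becomes O5.

Step 4
Reactants: 6 4-bromo-3,5-bis{[2-(trimethylsilyl)ethoxy]methoxy}phenol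
Product: 7 2-bromo-5-(methoxymethoxy)-1,3-bis{[2-(trimethylsilyl)ethoxy]methoxy}benzene
Conditions: MOMCl, i-Pr2NEt, CH2Cl2, 0 to 25 °C
Reagents that add atoms: chloromethyl methyl ether (MOMCl), COCCl
Why: Williamson-type alkylation of the lone phenol puts a MOM group, orthogonal to SEM, on the oxygen that must stay blocked while ring C is closed.

Step 5
Reactants: 8 2-methylbut-3-en-2-ol
Product: 9 triethyl[(2-methylbut-3-en-2-yl)oxy]silane
Conditions: TESOTf, 2,6-lutidine, CH2Cl2, 0 °C
Reagents that add atoms: triethylsilyl trifluoromethanesulfonate, CC[Si](CC)(CC)OS(=O)(=O)C(F)(F)F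
Why: Silylation with the reactive silyl triflate masks the tertiary OH, which would otherwise quench the organolithium reagents and bind boron.

Step 6
Reactants: 9 triethyl[(2-methylbut-3-en-2-yl)oxy]silane
Product: 10 triethyl{[2-methyl-4-(4,4,5,5-tetramethyl-1,3,2-dioxaborolan-2-yl)butan-2-yl]oxy}silane
Conditions: HBpin, [Ir(cod)Cl]2 (1.5 mol%), dppm (3 mol%), CH2Cl2, 25 °C
Reagents that add atoms: pinacolborane, CC1(C)OBOC1(C)C
Why: Iridium-catalysed anti-Markovnikov hydroboration of the monosubstituted alkene puts boron on the terminal carbon.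

Step 7
Reactants: 10 triethyl{[2-methyl-4-(4,4,5,5-tetramethyl-1,3,2-dioxaborolan-2-yl)butan-2-yl]oxy}silane; 7 2-bromo-5-(methoxymethoxy)-1,3-bis{[2-(trimethylsilyl)ethoxy]methoxy}benzene
Product: 12 2-{(2R)-5-methyl-2-(4,4,5,5-tetramethyl-1,3,2-dioxaborolan-2-yl)-5-[(triethylsilyl)oxy]hexyl}-5-(methoxymethoxy)-1,3-bis{[2-(trimethylsilyl)ethoxy]methoxy}benzene, via lithium vinylborate 11 (not isolated)
Conditions: vinyl bromide, t-BuLi, Et2O, −78 °C; add 10, −78 to 25 °C; then 7, Pd(OAc)2 (2 mol%), (Rp,Rp)-MandyPhos (2.4 mol%), NaOTf, THF, 60 °C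
Reagents that add atoms: vinyllithium, [Li]C=C (made from vinyl bromide, C=CBr, and tert-butyllithium, [Li]C(C)(C)C)
Why: Conjunctive cross-coupling, in which the aryl–palladium cation formed from 7 and zerovalent palladium binds the vinyl group of borate 11 and triggers a 1,2-metallate shift of the alkyl group from boron to carbon anti to palladium, reductive elimination then forms the aryl–CH2 bond, and the chiral MandyPhos ligand selects the alkene face and so sets the R centre.

Step 8
Reactants: 12 2-{(2R)-5-methyl-2-(4,4,5,5-tetramethyl-1,3,2-dioxaborolan-2-yl)-5-[(triethylsilyl)oxy]hexyl}-5-(methoxymethoxy)-1,3-bis{[2-(trimethylsilyl)ethoxy]methoxy}benzene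
Product: 15 5-(methoxymethoxy)-2-{(2R)-5-methyl-2-(prop-1-en-2-yl)-5-[(triethylsilyl)oxy]hexyl}-1,3-bis{[2-(trimethylsilyl)ethoxy]methoxy}benzene, via lithium isopropenylborate 13 (not isolated), via iodoalkyl boronic ester 14 (not isolated)
Conditions: 2-bromopropene, t-BuLi, THF, −78 °C; add 12, −78 to 0 °C; I2 (1.2 equiv), MeOH, −78 °C; NaOMe, MeOH, −78 to 25 °C; Na2S2O3 aq
Reagents that add atoms: isopropenyllithium, [Li]C(C)=C (made from 2-bromopropene, CC(Br)=C, and tert-butyllithium, [Li]C(C)(C)C); iodine, II (iodine of 14)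
Why: Zweifel olefination, in which iodine activates the alkenyl group of borate 13, the stereogenic carbon migrates from boron to carbon with retention (the second 1,2-metallate shift) and methoxide-induced anti elimination of boron and iodide releases the isopropenyl group, so the R centre is carried through unchanged.

Step 9
Reactants: 15 5-(methoxymethoxy)-2-{(2R)-5-methyl-2-(prop-1-en-2-yl)-5-[(triethylsilyl)oxy]hexyl}-1,3-bis{[2-(trimethylsilyl)ethoxy]methoxy}benzene
Product: 17 1-[6-(methoxymethoxy)-3-{(2R)-5-methyl-2-(prop-1-en-2-yl)-5-[(triethylsilyl)oxy]hexyl}-2,4-bis{[2-(trimethylsilyl)ethoxy]methoxy}phenyl]ethan-1-one, via aryllithium 16 (not isolated)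
Conditions: n-BuLi, THF, 0 °C; then MeC(O)N(OMe)Me, −78 to 0 °C
Reagents that add atoms: n-butyllithium, [Li]CCCC (lithium of 16); N-methoxy-N-methylacetamide, CC(=O)N(C)OC
Why: Directed ortho-metalation at the C–H flanked by OSEM and OMOM (the two remaining ring positions are equivalent), then acylation with the Weinreb amide, whose chelated tetrahedral adduct prevents over-addition.

Step 10
Reactants: 17 1-[6-(methoxymethoxy)-3-{(2R)-5-methyl-2-(prop-1-en-2-yl)-5-[(triethylsilyl)oxy]hexyl}-2,4-bis{[2-(trimethylsilyl)ethoxy]methoxy}phenyl]ethan-1-one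
Product: 18 1-{2,4-dihydroxy-3-[(2R)-5-hydroxy-5-methyl-2-(prop-1-en-2-yl)hexyl]-6-(methoxymethoxy)phenyl}ethan-1-one
Conditions: Bu4NF, H2NCH2CH2NH2, THF, 60 °C; NH4Cl aq
Reagents that add atoms: none
Why: Fluoride-induced desilylation, in which both aryl SEM ethers fragment (to fluorosilane, ethene and formaldehyde, the last trapped by the diamine) and the TES ether is cleaved, while the MOM ether on O5 is inert to fluoride, so only O1 and O7 are freed.

Step 11
Reactants: 1 resorcinol
Product: 20 2,4-dihydroxybenzaldehyde, via iminium chloride 19 (not isolated)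
Conditions: POCl3, DMF, MeCN, −15 to 25 °C; then H2O, 50 °C
Reagents that add atoms: N,N-dimethylformamide, CN(C)C=O (carbon of the formyl group; carbon and nitrogen of 19); phosphoryl chloride, O=P(Cl)(Cl)Cl (chloride of 19); water, O (oxygen of the formyl group)
Why: Vilsmeier–Haack formylation occurs para to one OH and ortho to the other, and hydrolysis of the iminium salt gives the aldehyde.

Step 12
Reactants: 20 2,4-dihydroxybenzaldehyde
Product: 21 2,4-bis(methoxymethoxy)benzaldehyde
Conditions: NaH, MOMCl, DMF, 0 to 25 °C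
Reagents that add atoms: chloromethyl methyl ether (MOMCl), COCCl
Why: Williamson-type alkylation of both phenoxides (NaH is needed for the hydrogen-bonded 2-OH) gives a base-stable aldehyde.

Step 13
Reactants: 18 1-{2,4-dihydroxy-3-[(2R)-5-hydroxy-5-methyl-2-(prop-1-en-2-yl)hexyl]-6-(methoxymethoxy)phenyl}ethan-1-one; 21 2,4-bis(methoxymethoxy)benzaldehyde
Product: 22 (2E)-3-[2,4-bis(methoxymethoxy)phenyl]-1-{2,4-dihydroxy-3-[(2R)-5-hydroxy-5-methyl-2-(prop-1-en-2-yl)hexyl]-6-(methoxymethoxy)phenyl}prop-2-en-1-one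
Conditions: KOH (50% aq), EtOH, 25 °C; then dilute HCl to pH 5, 0 °C
Reagents that add atoms: none
Why: Claisen–Schmidt condensation, in which the ketone enolate adds to the non-enolisable aldehyde and E1cB loss of water gives the conjugated E-enone, with cold acidification to avoid premature ring closure.

Step 14
Reactants: 22 (2E)-3-[2,4-bis(methoxymethoxy)phenyl]-1-{2,4-dihydroxy-3-[(2R)-5-hydroxy-5-methyl-2-(prop-1-en-2-yl)hexyl]-6-(methoxymethoxy)phenyl}prop-2-en-1-one
Product: 23 (2S)-2-[2,4-bis(methoxymethoxy)phenyl]-7-hydroxy-8-[(2R)-5-hydroxy-5-methyl-2-(prop-1-en-2-yl)hexyl]-5-(methoxymethoxy)-2,3-dihydro-4H-chromen-4-one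
Conditions: TRIP [3,3′-bis(2,4,6-triisopropylphenyl)-1,1′-binaphthyl-2,2′-diyl hydrogen phosphate] (10 mol%, enantiomer giving 2S), 4 Å MS, PhMe, 0 °C
Reagents that add atoms: none
Why: Proposed new method: an enantioselective 6-endo oxa-Michael cyclisation of an unactivated 2'-hydroxychalcone under chiral phosphoric acid catalysis, in which the P–OH hydrogen-bonds to the carbonyl of the aryl ketone (twisted out of plane by its two ortho oxygens, so the enone is more electrophilic) while the P=O accepts the hydrogen bond of the free 2'-OH (only O1 can close because O5 carries MOM), the 2,4-dialkoxyphenyl group stabilises positive charge at the β-carbon, and C–O bond formation inside the chiral hydrogen-bonded ion pair sets C2 as S; ring closure of a 6'-alkoxychalcone is strongly downhill, so reversal and racemisation are slow at 0 °C and the weak acid leaves MOM, the tertiary alcohol and the isopropenyl group alone; the closest known reaction types are the chiral phosphoric acid catalysed aza-Michael cyclisation of 2'-aminochalcones to 2-aryl-2,3-dihydroquinolin-4-ones and the amine–thiourea catalysed oxa-Michael cyclisation of activated alkylidene β-keto esters to flavanones.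

Step 15
Reactants: 23 (2S)-2-[2,4-bis(methoxymethoxy)phenyl]-7-hydroxy-8-[(2R)-5-hydroxy-5-methyl-2-(prop-1-en-2-yl)hexyl]-5-(methoxymethoxy)-2,3-dihydro-4H-chromen-4-one
Product: 24 norkurarinol, (2S)-2-(2,4-dihydroxyphenyl)-5,7-dihydroxy-8-[(2R)-5-hydroxy-5-methyl-2-(prop-1-en-2-yl)hexyl]-2,3-dihydro-4H-chromen-4-one
Conditions: HCl (1 M in MeOH), 25 °C
Reagents that add atoms: none
Why: Acid-catalysed acetal exchange with methanol removes the three MOM groups as dimethoxymethane at 25 °C, mild enough to leave the tertiary alcohol, the isopropenyl group and the C2–O bond (hence the 2S centre) untouched.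

## Compound list

1 | resorcinol | Oc1cccc(O)c1 | starting material
2 | 1,3-bis{[2-(trimethylsilyl)ethoxy]methoxy}benzene | C[Si](C)(C)CCOCOc1cccc(OCOCC[Si](C)(C)C)c1 | intermediate
3 | (2,6-bis{[2-(trimethylsilyl)ethoxy]methoxy}phenyl)lithium | [Li]c1c(OCOCC[Si](C)(C)C)cccc1OCOCC[Si](C)(C)C | intermediate, not isolated
4 | 2-bromo-1,3-bis{[2-(trimethylsilyl)ethoxy]methoxy}benzene | Brc1c(OCOCC[Si](C)(C)C)cccc1OCOCC[Si](C)(C)C | intermediate
5 | 2-(4-bromo-3,5-bis{[2-(trimethylsilyl)ethoxy]methoxy}phenyl)-4,4,5,5-tetramethyl-1,3,2-dioxaborolane | Brc1c(OCOCC[Si](C)(C)C)cc(B2OC(C)(C)C(C)(C)O2)cc1OCOCC[Si](C)(C)C | intermediate, not isolated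
6 | 4-bromo-3,5-bis{[2-(trimethylsilyl)ethoxy]methoxy}phenol | Brc1c(OCOCC[Si](C)(C)C)cc(O)cc1OCOCC[Si](C)(C)C | intermediate
7 | 2-bromo-5-(methoxymethoxy)-1,3-bis{[2-(trimethylsilyl)ethoxy]methoxy}benzene | Brc1c(OCOCC[Si](C)(C)C)cc(OCOC)cc1OCOCC[Si](C)(C)C | intermediate
8 | 2-methylbut-3-en-2-ol | C=CC(C)(C)O | starting material
9 | triethyl[(2-methylbut-3-en-2-yl)oxy]silane | C=CC(C)(C)O[Si](CC)(CC)CC | intermediate
10 | triethyl{[2-methyl-4-(4,4,5,5-tetramethyl-1,3,2-dioxaborolan-2-yl)butan-2-yl]oxy}silane | CC[Si](CC)(CC)OC(C)(C)CCB1OC(C)(C)C(C)(C)O1 | intermediate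
11 | lithium ethenyl{3-methyl-3-[(triethylsilyl)oxy]butyl}(pinacolato)borate | [Li+].C=C[B-]1(CCC(C)(C)O[Si](CC)(CC)CC)OC(C)(C)C(C)(C)O1 | intermediate, not isolated
12 | 2-{(2R)-5-methyl-2-(4,4,5,5-tetramethyl-1,3,2-dioxaborolan-2-yl)-5-[(triethylsilyl)oxy]hexyl}-5-(methoxymethoxy)-1,3-bis{[2-(trimethylsilyl)ethoxy]methoxy}benzene | CC[Si](CC)(CC)OC(C)(C)CC[C@H](Cc1c(OCOCC[Si](C)(C)C)cc(OCOC)cc1OCOCC[Si](C)(C)C)B1OC(C)(C)C(C)(C)O1 | intermediate
13 | lithium {(2R)-1-[4-(methoxymethoxy)-2,6-bis{[2-(trimethylsilyl)ethoxy]methoxy}phenyl]-5-methyl-5-[(triethylsilyl)oxy]hexan-2-yl}(pinacolato)(prop-1-en-2-yl)borate | [Li+].C=C(C)[B-]1(OC(C)(C)C(C)(C)O1)[C@H](CCC(C)(C)O[Si](CC)(CC)CC)Cc1c(OCOCC[Si](C)(C)C)cc(OCOC)cc1OCOCC[Si](C)(C)C | intermediate, not isolated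
14 | 2-{(3R)-1-iodo-2,6-dimethyl-3-{[4-(methoxymethoxy)-2,6-bis{[2-(trimethylsilyl)ethoxy]methoxy}phenyl]methyl}-6-[(triethylsilyl)oxy]heptan-2-yl}-4,4,5,5-tetramethyl-1,3,2-dioxaborolane (both epimers at C-2 of the heptane chain) | ICC(C)(B1OC(C)(C)C(C)(C)O1)[C@H](CCC(C)(C)O[Si](CC)(CC)CC)Cc1c(OCOCC[Si](C)(C)C)cc(OCOC)cc1OCOCC[Si](C)(C)C | intermediate, not isolated
15 | 5-(methoxymethoxy)-2-{(2R)-5-methyl-2-(prop-1-en-2-yl)-5-[(triethylsilyl)oxy]hexyl}-1,3-bis{[2-(trimethylsilyl)ethoxy]methoxy}benzene | C=C(C)[C@H](CCC(C)(C)O[Si](CC)(CC)CC)Cc1c(OCOCC[Si](C)(C)C)cc(OCOC)cc1OCOCC[Si](C)(C)C | intermediate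
16 | [6-(methoxymethoxy)-3-{(2R)-5-methyl-2-(prop-1-en-2-yl)-5-[(triethylsilyl)oxy]hexyl}-2,4-bis{[2-(trimethylsilyl)ethoxy]methoxy}phenyl]lithium | C=C(C)[C@H](CCC(C)(C)O[Si](CC)(CC)CC)Cc1c(OCOCC[Si](C)(C)C)cc(OCOC)c([Li])c1OCOCC[Si](C)(C)C | intermediate, not isolated
17 | 1-[6-(methoxymethoxy)-3-{(2R)-5-methyl-2-(prop-1-en-2-yl)-5-[(triethylsilyl)oxy]hexyl}-2,4-bis{[2-(trimethylsilyl)ethoxy]methoxy}phenyl]ethan-1-one | C=C(C)[C@H](CCC(C)(C)O[Si](CC)(CC)CC)Cc1c(OCOCC[Si](C)(C)C)cc(OCOC)c(C(C)=O)c1OCOCC[Si](C)(C)C | intermediate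
18 | 1-{2,4-dihydroxy-3-[(2R)-5-hydroxy-5-methyl-2-(prop-1-en-2-yl)hexyl]-6-(methoxymethoxy)phenyl}ethan-1-one | C=C(C)[C@H](CCC(C)(C)O)Cc1c(O)cc(OCOC)c(C(C)=O)c1O | intermediate
19 | N-[(2,4-dihydroxyphenyl)methylidene]-N-methylmethanaminium chloride | C[N+](C)=Cc1ccc(O)cc1O.[Cl-] | intermediate, not isolated
20 | 2,4-dihydroxybenzaldehyde | O=Cc1ccc(O)cc1O | intermediate
21 | 2,4-bis(methoxymethoxy)benzaldehyde | COCOc1ccc(C=O)c(OCOC)c1 | intermediate
22 | (2E)-3-[2,4-bis(methoxymethoxy)phenyl]-1-{2,4-dihydroxy-3-[(2R)-5-hydroxy-5-methyl-2-(prop-1-en-2-yl)hexyl]-6-(methoxymethoxy)phenyl}prop-2-en-1-one | C=C(C)[C@H](CCC(C)(C)O)Cc1c(O)cc(OCOC)c(C(=O)/C=C/c2ccc(OCOC)cc2OCOC)c1O | intermediate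
23 | (2S)-2-[2,4-bis(methoxymethoxy)phenyl]-7-hydroxy-8-[(2R)-5-hydroxy-5-methyl-2-(prop-1-en-2-yl)hexyl]-5-(methoxymethoxy)-2,3-dihydro-4H-chromen-4-one | C=C(C)[C@H](CCC(C)(C)O)Cc1c(O)cc(OCOC)c2c1O[C@H](c1ccc(OCOC)cc1OCOC)CC2=O | intermediate
24 | norkurarinol, (2S)-2-(2,4-dihydroxyphenyl)-5,7-dihydroxy-8-[(2R)-5-hydroxy-5-methyl-2-(prop-1-en-2-yl)hexyl]-2,3-dihydro-4H-chromen-4-one | C=C(C)[C@H](CCC(C)(C)O)Cc1c(O)cc(O)c2c1O[C@H](c1ccc(O)cc1O)CC2=O | target

## Step count and risks

Total step count: 15. Longest linear sequence: 11 steps (steps 1–4, 7–10 and 13–15 from resorcinol); steps 5–6 and 11–12 are side branches.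

**Step 7 (conjunctive coupling).** The aryl bromide carries two ortho acetal oxygens and is electron-rich, which is outside the electrophiles shown for this reaction, so alkene binding at palladium or the enantioselectivity may suffer. The fallback sets out from 7 and sets the stereocentre by alkene diboration instead of by the metallate shift. Commercial 2-methylhex-5-en-2-ol F1 is silylated (TESOTf, 2,6-lutidine) to triethyl[(2-methylhex-5-en-2-yl)oxy]silane F2. Enantioselective diboration (B2pin2, Pt(dba)3, TADDOL-derived phosphonite, THF, 60 °C) gives the (S)-1,2-bis(boronate) F3. Suzuki–Miyaura coupling of its primary C–B bond with 7 (Pd(OAc)2, RuPhos, KOH, THF/H2O, 70 °C) gives 12, where the route is rejoined before step 8.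

**Step 13 (Claisen–Schmidt condensation).** The free 4-OH of 18 is deprotonated under the conditions and deactivates the hindered ketone, so conversion may be poor. The fallback sets out from 18 and masks that phenol first. MOMCl and K2CO3 in acetone alkylate only the non-chelated 4-OH to give 1-{2-hydroxy-3-[(2R)-5-hydroxy-5-methyl-2-(prop-1-en-2-yl)hexyl]-4,6-bis(methoxymethoxy)phenyl}ethan-1-one F4, a ketone of the type that is known to condense cleanly. Condensation with 21 (KOH, EtOH) gives the chalcone F5, cyclisation as in step 14 gives the 7-O-MOM flavanone F6, and the conditions of step 15 remove all four MOM groups, so the route is rejoined at 24.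

**Step 14 (proposed new cyclisation).** The acid may be too weak to turn the chalcone over, or the enantioselectivity may be low or eroded by reversal. The fallback uses known chemistry and sets out from 22: NaOAc in EtOH at reflux cyclises 22 under equilibrium control to 23 and its 2R epimer F7 in about equal amounts. Because the side chain already holds a fixed R centre these are diastereomers, and they are separated by preparative HPLC. F7 is put back under the same conditions, where it re-equilibrates through 22, and the route is rejoined at 23.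

Further compounds
F1 | step 7 | 2-methylhex-5-en-2-ol | C=CCCC(C)(C)O
F2 | step 7 | triethyl[(2-methylhex-5-en-2-yl)oxy]silane | C=CCCC(C)(C)O[Si](CC)(CC)CC
F3 | step 7 | triethyl{[(5S)-2-methyl-5,6-bis(4,4,5,5-tetramethyl-1,3,2-dioxaborolan-2-yl)hexan-2-yl]oxy}silane | CC[Si](CC)(CC)OC(C)(C)CC[C@H](CB1OC(C)(C)C(C)(C)O1)B1OC(C)(C)C(C)(C)O1
F4 | step 13 | 1-{2-hydroxy-3-[(2R)-5-hydroxy-5-methyl-2-(prop-1-en-2-yl)hexyl]-4,6-bis(methoxymethoxy)phenyl}ethan-1-one | C=C(C)[C@H](CCC(C)(C)O)Cc1c(OCOC)cc(OCOC)c(C(C)=O)c1O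
F5 | step 13 | (2E)-3-[2,4-bis(methoxymethoxy)phenyl]-1-{2-hydroxy-3-[(2R)-5-hydroxy-5-methyl-2-(prop-1-en-2-yl)hexyl]-4,6-bis(methoxymethoxy)phenyl}prop-2-en-1-one | C=C(C)[C@H](CCC(C)(C)O)Cc1c(OCOC)cc(OCOC)c(C(=O)/C=C/c2ccc(OCOC)cc2OCOC)c1O
F6 | step 13 | (2S)-2-[2,4-bis(methoxymethoxy)phenyl]-8-[(2R)-5-hydroxy-5-methyl-2-(prop-1-en-2-yl)hexyl]-5,7-bis(methoxymethoxy)-2,3-dihydro-4H-chromen-4-one | C=C(C)[C@H](CCC(C)(C)O)Cc1c(OCOC)cc(OCOC)c2c1O[C@H](c1ccc(OCOC)cc1OCOC)CC2=O
F7 | step 14 | (2R)-2-[2,4-bis(methoxymethoxy)phenyl]-7-hydroxy-8-[(2R)-5-hydroxy-5-methyl-2-(prop-1-en-2-yl)hexyl]-5-(methoxymethoxy)-2,3-dihydro-4H-chromen-4-one | C=C(C)[C@H](CCC(C)(C)O)Cc1c(O)cc(OCOC)c2c1O[C@@H](c1ccc(OCOC)cc1OCOC)CC2=O
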